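Cuts: (a) the C6–O acyl bond, giving the 6α-alcohol and O-silyl p-coumaric acid; (b) the C6, C7 and C8 hydrogens, back to the C7=C8–C6=O enone; (c) C7=C8, back to a ring A keto aldehyde; (d) C4=C15, C5–C6 and C10–C9, back to 3-methylcyclohexenone.
Enabling feature: in ring B the oxygen-bearing C6 sits next to the isopropyl-bearing C7, and C6 and C8 are 1,5-related through C5–C10–C9. An isobutyl ketone on C5 and an acetaldehyde arm on C10 can therefore form only one unstrained ring, by joining C7 to C8.
Forward order: ring A is bought. C9–C8 (vinyl) and C6, C7 and the isopropyl group C11–C13 (3-methylbutanal) are attached in one flask. C15 is then added, the vinyl group is oxidised to the aldehyde, ring B is closed, the enone is reduced and the ester is joined last.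
Stereochemistry: C10 comes from a chiral carbene–copper catalyst, C5 from kinetic enolate trapping anti to the vinyl group, and C7 and C6 from one dissolving-metal reduction of the trans-fused enone. The (E)-alkene is bought with the acid.

Key step: step 7

Remark on numbering: eudesmane numbering is used for all compounds (ring A: C1–C5 and C10; ring B: C5–C10; C14 angular methyl; C15 methylidene carbon; C11–C13 isopropyl).
Remark on step 1: the sense of induction of the carbene ligand with the vinyl Grignard reagent is not asserted; the enantiomer of the imidazolinium salt that furnishes 10R is the one used.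

Step 1
Reactants: 1 3-methylcyclohex-2-en-1-one; 2 vinylmagnesium bromide; 3 3-methylbutanal
Product: 5 (2S,3R)-3-ethenyl-2-[(1S)-1-hydroxy-3-methylbutyl]-3-methylcyclohexan-1-one, via magnesium enolate 4 (not isolated)
Conditions: Cu(OTf)2 (3 mol %), 1-(1-hydroxy-3,3-dimethylbutan-2-yl)-3-mesityl-4,5-dihydroimidazolium hexafluorophosphate (4 mol %, whichever enantiomer gives the (3R)-enolate 4), 2 added slowly, Et2O, −30 °C; then 3, −78 °C
Reagents that add atoms: vinylmagnesium bromide, C=C[Mg]Br; 3-methylbutanal, CC(C)CC=O
Why: Copper–carbene-catalysed asymmetric conjugate addition of a Grignard reagent to a β-substituted cyclohexenone fixes the quaternary C10 under catalyst control, and the regiodefined enolate 4 then undergoes a Zimmerman–Traxler aldol addition in which the flat vinyl group sits pseudoaxial beside the geminal methyl group and the aldehyde enters axially on the opposite face of C5, so that C6 comes out trans to C9 as the kinetic product; because vinyl and methyl differ little in size this is the least secure stereocentre of the route, any C5 epimer is removed by chromatography at 6, and the C6 carbinol centre (anti aldol expected) is erased in step 6.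

Step 2
Reactants: 5 (2S,3R)-3-ethenyl-2-[(1S)-1-hydroxy-3-methylbutyl]-3-methylcyclohexan-1-one
Product: 6 (2S,3R)-2-[(1S)-1-(tert-butyldimethylsilyloxy)-3-methylbutyl]-3-ethenyl-3-methylcyclohexan-1-one
Conditions: TBSOTf, 2,6-lutidine, CH2Cl2, −78 to 0 °C
Reagents that add atoms: tert-butyldimethylsilyl trifluoromethanesulfonate, CC(C)(C)[Si](C)(C)OS(=O)(=O)C(F)(F)F
Why: A silyl triflate with a hindered pyridine base silylates the congested aldol hydroxyl at low temperature without the retro-aldol cleavage or C5 epimerisation that alkoxide-forming conditions would invite, and no stereocentre is touched.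

Step 3
Reactants: 6 (2S,3R)-2-[(1S)-1-(tert-butyldimethylsilyloxy)-3-methylbutyl]-3-ethenyl-3-methylcyclohexan-1-one
Product: 7 tert-butyl({(1S)-1-[(1S,2R)-2-ethenyl-2-methyl-6-methylidenecyclohexyl]-3-methylbutyl}oxy)dimethylsilane
Conditions: Zn, CH2Br2, TiCl4, THF–CH2Cl2, 0 to 25 °C
Reagents that add atoms: dibromomethane, BrCBr
Why: The gem-dimetallic reagent of the Takai–Lombardo methylenation is nucleophilic but essentially non-basic, so the hindered and enolisable β-silyloxy ketone is converted into the C4=C15 methylidene group without the C5 epimerisation or β-elimination of the silyloxy group that a phosphorus ylide could cause.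

Step 4
Reactants: 7 tert-butyl({(1S)-1-[(1S,2R)-2-ethenyl-2-methyl-6-methylidenecyclohexyl]-3-methylbutyl}oxy)dimethylsilane
Product: 9 2-{(1R,2S)-2-[(1S)-1-(tert-butyldimethylsilyloxy)-3-methylbutyl]-1-methyl-3-methylidenecyclohexyl}ethan-1-ol, via catechol boronate 8 (not isolated)
Conditions: catecholborane (2 equiv), RhCl(PPh3)3 (2 mol %), THF, 20 °C; then aq NaOH, 30 % H2O2, 0 °C
Reagents that add atoms: hydrogen peroxide, OO
Why: Rhodium-catalysed hydroboration with catecholborane discriminates far more sharply by alkene substitution than 9-BBN does, so the monosubstituted C8=C9 vinyl group reacts in the anti-Markovnikov sense while the 1,1-disubstituted and flanked C4=C15 alkene is left alone, and oxidation of the C–B bond gives the primary C8 alcohol without creating a stereocentre.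

Step 5
Reactants: 9 2-{(1R,2S)-2-[(1S)-1-(tert-butyldimethylsilyloxy)-3-methylbutyl]-1-methyl-3-methylidenecyclohexyl}ethan-1-ol
Product: 10 (1S)-1-[(1S,2R)-2-(2-hydroxyethyl)-2-methyl-6-methylidenecyclohexyl]-3-methylbutan-1-ol
Conditions: Bu4NF, THF, 25 to 45 °C
Reagents that add atoms: none
Why: Fluoride-induced desilylation cleaves only the Si–O bond under conditions that are not acidic enough to move the exocyclic alkene and that cannot affect any stereocentre.

Step 6
Reactants: 10 (1S)-1-[(1S,2R)-2-(2-hydroxyethyl)-2-methyl-6-methylidenecyclohexyl]-3-methylbutan-1-ol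
Product: 11 2-[(1R,2S)-1-methyl-2-(3-methylbutanoyl)-3-methylidenecyclohexyl]acetaldehyde
Conditions: (COCl)2, DMSO, CH2Cl2, −78 °C; then Et3N, −78 to −20 °C
Reagents that add atoms: none
Why: In the Swern oxidation both hydroxyl groups are turned into alkoxysulfonium ions before the base is added, so the C8 aldehyde and the C6 ketone appear together and the lactol-to-lactone pathway open to a 1,5-diol with slower oxidants is avoided, while the short and cold exposure to the amine leaves the allylic C5–H in place.

Step 7
Reactants: 11 2-[(1R,2S)-1-methyl-2-(3-methylbutanoyl)-3-methylidenecyclohexyl]acetaldehyde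
Product: 13 (5S,10R)-eudesma-4(15),7-dien-6-one [(4aR,8aS)-4a-methyl-8-methylidene-2-(propan-2-yl)-4a,5,6,7,8,8a-hexahydronaphthalen-1(4H)-one], via aldol 12 (not isolated)
Conditions: Bn2NH·CF3CO2H (0.3 equiv), 4 Å molecular sieves, toluene (0.01 M), 50 °C
Reagents that add atoms: none
Why: The ammonium salt converts the C8 aldehyde reversibly into an iminium ion and at the same time catalyses enolisation of the C6 ketone; the C6=C7 enol attacks C8 through C7, and loss of the amine, or of water from aldol 12, leaves the conjugated C7=C8 double bond. The closest known reaction type is the amine-salt-catalysed intramolecular aldol condensation of 1,5-keto aldehydes to cyclohexenones, that is the ring-closing half of a Robinson annulation with an aldehyde as the acceptor. Ring B closes in the 6-(enolendo)-exo-trig mode, because the enol C6=C7 bond lies inside the ring being formed and the C8 heteroatom double bond outside it. No stereocentre is created: C5 and C10 are carried through, and only the chair of ring A with the C5 acyl group and the C10 acetaldehyde arm both equatorial can close, which leads straight to the trans-fused product. The selectivity needed is C7 rather than C5 or C9 as nucleophile: a bond from C5 to C8 or from C9 to C6 would give a cyclobutanol and falls apart again, while enolisation towards C5 would give a tetrasubstituted dienol in which the C6 oxygen is pressed against C15H2 and C7 against the C10 substituents, the same allylic strain that allows 2-methylidene-6,6-dialkylcyclohexyl ketones of the γ-damascone type to be condensed at their outer α-carbon with the exocyclic alkene intact. The near-neutral salt, moderate temperature and high dilution are chosen to keep C5–H exchange and intermolecular condensation through the aldehyde enamine slow.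

Step 8
Reactants: 13 (5S,10R)-eudesma-4(15),7-dien-6-one
Product: 16 (5S,6S,7S,10R)-eudesm-4(15)-en-6-ol (6α-hydroxy and 7β-isopropyl both equatorial; trans-decalin), via lithium enolate 14 (not isolated), via ketone 15 (not isolated)
Conditions: Li (10 equiv), liquid NH3–THF, EtOH (8 equiv), −78 to −33 °C
Reagents that add atoms: none
Why: Dissolving-metal reduction adds two electrons and a proton to the enone to give the C6–C7 enolate, ethanol protonates C7 axially from the α face so that the isopropyl group becomes equatorial (7β), and the liberated ketone is reduced at once through its ketyl to the thermodynamically preferred equatorial 6α-alcohol between two equatorial neighbours, whereas hydride reagents would approach from the α face away from the angular methyl and give the axial epimer, and the unconjugated C4=C15 alkene accepts no electron.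

Step 9
Reactants: 17 (E)-4-hydroxycinnamic acid
Product: 19 (E)-3-[4-(tert-butyldimethylsilyloxy)phenyl]prop-2-enoic acid, via bis-silyl derivative 18 (not isolated)
Conditions: TBSCl (2.3 equiv), imidazole, DMF, 25 °C; then AcOH–THF–H2O, 25 °C
Reagents that add atoms: tert-butyldimethylsilyl chloride, CC(C)(C)[Si](C)(C)Cl
Why: Silyl chloride and imidazole silylate both acidic oxygens, and the far more labile silyl ester is then hydrolysed selectively in aqueous acetic acid, which leaves the aryl silyl ether and the (E)-alkene untouched.

Step 10
Reactants: 16 (5S,6S,7S,10R)-eudesm-4(15)-en-6-ol; 19 (E)-3-[4-(tert-butyldimethylsilyloxy)phenyl]prop-2-enoic acid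
Product: 20 (5S,6S,7S,10R)-eudesm-4(15)-en-6-yl (E)-3-[4-(tert-butyldimethylsilyloxy)phenyl]prop-2-enoate
Conditions: 19 (1.5 equiv), DCC, DMAP (0.5 equiv), CH2Cl2, 0 to 25 °C
Reagents that add atoms: (E)-3-[4-(tert-butyldimethylsilyloxy)phenyl]prop-2-enoic acid, O=C(O)/C=C/c1ccc(O[Si](C)(C)C(C)(C)C)cc1
Why: Steglich esterification through the acylpyridinium ion acylates the hindered equatorial C6 hydroxyl with retention because only its O–H bond is broken, and the silyl ether keeps the phenol from competing as a nucleophile.

Step 11
Reactants: 20 (5S,6S,7S,10R)-eudesm-4(15)-en-6-yl (E)-3-[4-(tert-butyldimethylsilyloxy)phenyl]prop-2-enoate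
Product: 21 (5S,6S,7S,10R)-eudesm-4(15)-en-6-yl (E)-3-(4-hydroxyphenyl)prop-2-enoate (CNP0321375.1)
Conditions: Bu4NF, AcOH (1:1), THF, 0 °C
Reagents that add atoms: none
Why: The aryl silyl ether is by far the most fluoride-labile group present, and buffering with acetic acid keeps the phenoxide from attacking the cinnamate, so this desilylation leaves the ester, the (E)-alkene, the exocyclic alkene and all four stereocentres unchanged.

Compound list
1 | 3-methylcyclohex-2-en-1-one | CC1=CC(=O)CCC1 | starting material
2 | vinylmagnesium bromide | C=C[Mg]Br | starting material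
3 | 3-methylbutanal | CC(C)CC=O | starting material
4 | bromomagnesium (3R)-3-ethenyl-3-methylcyclohex-1-en-1-olate | Br[Mg]OC1=C[C@@](C)(C=C)CCC1 | intermediate (not isolated)
5 | (2S,3R)-3-ethenyl-2-[(1S)-1-hydroxy-3-methylbutyl]-3-methylcyclohexan-1-one | O=C1CCC[C@](C)(C=C)[C@H]1[C@@H](O)CC(C)C | intermediate
6 | (2S,3R)-2-[(1S)-1-(tert-butyldimethylsilyloxy)-3-methylbutyl]-3-ethenyl-3-methylcyclohexan-1-one | O=C1CCC[C@](C)(C=C)[C@H]1[C@@H](O[Si](C)(C)C(C)(C)C)CC(C)C | intermediate
7 | tert-butyl({(1S)-1-[(1S,2R)-2-ethenyl-2-methyl-6-methylidenecyclohexyl]-3-methylbutyl}oxy)dimethylsilane | C=C1CCC[C@](C)(C=C)[C@H]1[C@@H](O[Si](C)(C)C(C)(C)C)CC(C)C | intermediate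
8 | catechol boronate of 7 at C8 (2-alkyl-1,3,2-benzodioxaborole) | C=C1CCC[C@](C)(CCB2Oc3ccccc3O2)[C@H]1[C@@H](O[Si](C)(C)C(C)(C)C)CC(C)C | intermediate (not isolated)
9 | 2-{(1R,2S)-2-[(1S)-1-(tert-butyldimethylsilyloxy)-3-methylbutyl]-1-methyl-3-methylidenecyclohexyl}ethan-1-ol | C=C1CCC[C@](C)(CCO)[C@H]1[C@@H](O[Si](C)(C)C(C)(C)C)CC(C)C | intermediate
10 | (1S)-1-[(1S,2R)-2-(2-hydroxyethyl)-2-methyl-6-methylidenecyclohexyl]-3-methylbutan-1-ol | C=C1CCC[C@](C)(CCO)[C@H]1[C@@H](O)CC(C)C | intermediate
11 | 2-[(1R,2S)-1-methyl-2-(3-methylbutanoyl)-3-methylidenecyclohexyl]acetaldehyde | C=C1CCC[C@](C)(CC=O)[C@H]1C(=O)CC(C)C | intermediate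
12 | (5S,10R)-8-hydroxyeudesm-4(15)-en-6-one (C7 and C8 undefined, both lost on dehydration) | C=C1CCC[C@]2(C)CC(O)C(C(C)C)C(=O)[C@@H]12 | intermediate (not isolated)
13 | (5S,10R)-eudesma-4(15),7-dien-6-one | C=C1CCC[C@]2(C)CC=C(C(C)C)C(=O)[C@@H]12 | intermediate
14 | lithium (5S,10R)-eudesma-4(15),6-dien-6-olate | C=C1CCC[C@]2(C)CCC(C(C)C)=C(O[Li])[C@@H]12 | intermediate (not isolated)
15 | (5S,7S,10R)-eudesm-4(15)-en-6-one | C=C1CCC[C@]2(C)CC[C@@H](C(C)C)C(=O)[C@@H]12 | intermediate (not isolated)
16 | (5S,6S,7S,10R)-eudesm-4(15)-en-6-ol | C=C1CCC[C@]2(C)CC[C@@H](C(C)C)[C@H](O)[C@@H]12 | intermediate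
17 | (E)-4-hydroxycinnamic acid | O=C(O)/C=C/c1ccc(O)cc1 | starting material
18 | tert-butyldimethylsilyl (E)-3-[4-(tert-butyldimethylsilyloxy)phenyl]prop-2-enoate | CC(C)(C)[Si](C)(C)OC(=O)/C=C/c1ccc(O[Si](C)(C)C(C)(C)C)cc1 | intermediate (not isolated)
19 | (E)-3-[4-(tert-butyldimethylsilyloxy)phenyl]prop-2-enoic acid | O=C(O)/C=C/c1ccc(O[Si](C)(C)C(C)(C)C)cc1 | intermediate
20 | (5S,6S,7S,10R)-eudesm-4(15)-en-6-yl (E)-3-[4-(tert-butyldimethylsilyloxy)phenyl]prop-2-enoate | C=C1CCC[C@]2(C)CC[C@@H](C(C)C)[C@H](OC(=O)/C=C/c3ccc(O[Si](C)(C)C(C)(C)C)cc3)[C@@H]12 | intermediate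
21 | (5S,6S,7S,10R)-eudesm-4(15)-en-6-yl (E)-3-(4-hydroxyphenyl)prop-2-enoate | C=C1CCC[C@]2(C)CC[C@@H](C(C)C)[C@H](OC(=O)/C=C/c3ccc(O)cc3)[C@@H]12 | target

Total step count: 11. Longest linear sequence: 10 (steps 1–8, 10 and 11); step 9 is a one-step side branch.

Steps most likely to fail

Step 1. With the small sp2 Grignard reagent, direct 1,2-addition and eroded enantioselectivity may compete with the conjugate addition. Facial selectivity at C5 may also be poor, because vinyl and methyl shield the enolate almost equally. The fallback sets out from 1 and comes back at 5. Trimethylsilylacetylene is hydroaluminated with iBu2AlH to diisobutyl[1-(trimethylsilyl)ethenyl]aluminium F1. This reagent is added to 1 under CuCl2·2H2O and a chiral sulfonate-bearing imidazolinium salt, a conjugate addition established for β-substituted cyclic enones. The reaction is quenched with Et3SiOTf to give the triethylsilyl enol ether F2. MeLi, then ZnCl2 and 3 at −78 °C give the silylated aldol F3. Here the much larger 1-silylethenyl group, rather than a vinyl group, blocks one face of C5. Protodesilylation with CF3CO2H in CH2Cl2 then returns 5.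

Step 7. Enolisation towards C5 may compete and cause epimerisation at C5 or migration of C4=C15 into conjugation. Enolisation of the hindered ketone at C7 may be too slow, so that intermolecular condensation of the aldehyde takes over. The fallback sets out from 11 and comes back at 13. It makes the same C7=C8 bond and the same ring by ring-closing metathesis under neutral conditions.
- The aldehyde alone is methylenated with Ph3P=CH2 (1 equiv, −78 °C) to the allyl ketone F4.
- Irreversible kinetic deprotonation with LiN(iPr)2 at −78 °C takes the accessible C7–H, and dimethyl(methylidene)ammonium iodide gives the Mannich base F5.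
- MeI gives the ammonium iodide F6, which loses trimethylamine on NaHCO3 to give the α-methylidene ketone F7.
- The second-generation Hoveyda–Grubbs catalyst in toluene closes ring B to 13 with loss of ethene.

Metathesis onto C4=C15 would require a bridgehead alkene and cannot interfere.

Step 8. In the basic medium the transient ketone 15 may suffer migration of C4=C15 into conjugation followed by over-reduction. The enolate may also be protonated incompletely, so that the reduction stops at the ketone, or selectivity at C6 may be insufficient. The fallback sets out from 13 and comes back at 16, and it separates the two reductions. Conjugate reduction with [(Ph3P)CuH]6 in moist toluene touches only the enone and, after protonation of C7 from the α face, gives ketone 15, which is now isolated. Single-electron reduction with SmI2, H2O and Et3N in THF then gives the equatorial alcohol 16 through the ketyl without strong base. This detour makes no new compound (F0).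

Further compounds
F1 | step 1 | diisobutyl[1-(trimethylsilyl)ethenyl]aluminium | C=C([Si](C)(C)C)[Al](CC(C)C)CC(C)C
F2 | step 1 | triethyl({(3S)-3-methyl-3-[1-(trimethylsilyl)ethenyl]cyclohex-1-en-1-yl}oxy)silane | CC[Si](CC)(CC)OC1=C[C@@](C)(C(=C)[Si](C)(C)C)CCC1
F3 | step 1 | (2S,3S)-2-[(1S)-1-hydroxy-3-methylbutyl]-3-methyl-3-[1-(trimethylsilyl)ethenyl]cyclohexan-1-one | O=C1CCC[C@](C)(C(=C)[Si](C)(C)C)[C@H]1[C@@H](O)CC(C)C
F4 | step 7 | 3-methyl-1-[(1S,2R)-2-methyl-6-methylidene-2-(prop-2-en-1-yl)cyclohexyl]butan-1-one | C=C1CCC[C@](C)(CC=C)[C@H]1C(=O)CC(C)C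
F5 | step 7 | 2-[(dimethylamino)methyl]-3-methyl-1-[(1S,2R)-2-methyl-6-methylidene-2-(prop-2-en-1-yl)cyclohexyl]butan-1-one (C7 undefined) | C=C1CCC[C@](C)(CC=C)[C@H]1C(=O)C(CN(C)C)C(C)C
F6 | step 7 | trimethylammonium iodide derived from F5 by N-methylation | C=C1CCC[C@](C)(CC=C)[C@H]1C(=O)C(C[N+](C)(C)C)C(C)C.[I-]
F7 | step 7 | 3-methyl-2-methylidene-1-[(1S,2R)-2-methyl-6-methylidene-2-(prop-2-en-1-yl)cyclohexyl]butan-1-one | C=C1CCC[C@](C)(CC=C)[C@H]1C(=O)C(=C)C(C)C
F0 | step 8 | none | none
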